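**Assumption:** compound 2 is bought as the cheap diltiazem intermediate (2R,3S)-methyl 3-(4-methoxyphenyl)glycidate. MOM = CH2OCH3. The C2 stereocenter of 1 has the (S) configuration, as derived from the target SMILES.

## Retrosynthetic overview
1. Target 1 ⇐ removal of three MOM groups ⇐ flavanone ring closure by intramolecular Mitsunobu O-arylation (SN2 with inversion) at a benzylic carbinol.
2. The 2'-hydroxyaryl β-hydroxy ketone ⇐ photochemical Ni-catalysed acyl–aryl cross-coupling (forms C4–C4a) between an A-ring aryl iodide (prenylated phloroglucinol) and a chiral dihydrocoumarin lactone.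
3. The lactone carries the only stereocenter, from the commercial glycidate (SmI2 opening). Ring order: lactone (2'-oxygen installed by OH-directed C–H silylation), then B-ring pyran (selenocyclisation/elimination), then the A-ring prenyl arene (from phloroglucinol), then the flavanone C-ring last.

## Route

**Step 1**
Reactants: 2, methyl (2R,3S)-3-(4-methoxyphenyl)oxirane-2-carboxylate
Product: 3, methyl (R)-3-hydroxy-3-(4-methoxyphenyl)propanoate
Conditions: SmI2, MeOH, THF, –78 → 0 °C
Reagents that add atoms: none (the two H come from MeOH)
Why: SmI2 reductively cleaves the epoxide C–O bond α to the ester (α,β-epoxy ester to β-hydroxy ester). The benzylic C–O bond is untouched, so the stereocenter is inherited from 2; the descriptor changes from S to R only because CIP priorities change.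

**Step 2**
Reactants: 3
Product: 4, methyl 2-[(3R)-1,1-diethyl-5-methoxy-3H-2,1-benzoxasilol-3-yl]acetate
Conditions: Et2SiH2, [Ir(cod)OMe]2 (1 mol%), THF, rt; then norbornene, Me4-phenanthroline, 100 °C
Reagents that add atoms: diethylsilane, CC[SiH2]CC
Why: Hydroxyl-directed Ir-catalysed ortho C–H silylation via the (hydrido)silyl ether (Hartwig type) puts silicon on the single ortho position next to the carbinol, and no bond to the stereocenter is broken.

**Step 3**
Reactants: 4
Product: 5, (4R)-4-hydroxy-7-methoxychroman-2-one
Conditions: 30% H2O2, KF, KHCO3, THF/MeOH, 50 °C; then DMAP (cat.), PhMe, 60 °C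
Reagents that add atoms: hydrogen peroxide, OO
Why: Tamao–Fleming oxidation turns C–Si into C–OH (the 2'-oxygen). The phenol then closes onto the methyl ester to a six-membered lactone, which masks both the 2'-OH and the acid and avoids o-quinone-methide formation.

**Step 4**
Reactants: 5
Product: 6, (4R)-4-hydroxy-6-iodo-7-methoxychroman-2-one
Conditions: NIS, MeCN, 0 °C → rt, dark
Reagents that add atoms: N-iodosuccinimide, O=C1CCC(=O)N1I
Why: Electrophilic iodination goes to C6, which is ortho to OMe and para to the acyloxy oxygen. This is B-ring C5', the future pyran carbon. C8 is disfavoured because it lies between two oxygens.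

**Step 5**
Reactants: 6
Product: 7, (4R)-4-hydroxy-7-methoxy-6-(3-methylbut-2-enyl)chroman-2-one
Conditions: prenyl-SnBu3, Pd(PPh3)4 (5 mol%), LiCl, DMF, 80 °C
Reagents that add atoms: prenyltributylstannane, CC(C)=CC[Sn](CCCC)(CCCC)CCCC
Why: Stille allyl–aryl coupling; reductive elimination at the unhindered CH2 terminus gives the linear prenyl arene.

**Step 6**
Reactants: 7
Product: 8, (4R)-4-hydroxy-8,8-dimethyl-3,4-dihydro-2H,8H-pyrano[3,2-g]chromen-2-one (the B ring carries the 2,2-dimethylchromene)
Conditions: PhSeCl, NaHCO3, CH2Cl2, –78 °C → rt; then 30% H2O2, pyridine, 0 °C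
Reagents that add atoms: none (PhSe and the O-methyl group are lost as PhSeOH and MeCl)
Why: Selenocyclisation with the OMe oxygen attacking the tertiary carbon (6-endo, Markovnikov) gives a 3-phenylselanylchroman after chloride demethylation of the oxonium. Selenoxide syn-elimination then uses the only β-H (C4), giving the 2H-chromene under neutral conditions, so the β-hydroxy lactone does not dehydrate.

**Step 7**
Reactants: 9, phloroglucinol
Product: 10, 2-(3-methylbut-2-enyl)benzene-1,3,5-triol
Conditions: prenyl bromide (1.0 equiv), NaOH (1 equiv), H2O, 0 °C → rt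
Reagents that add atoms: prenyl bromide, CC(C)=CCBr
Why: C-alkylation of the phloroglucinol ring through its phenoxide (no stereocenter involved).

**Step 8**
Reactants: 10
Product: 11, 5-OTBS ether of 10 (silyl group on the OH para to the prenyl)
Conditions: TBSCl (1.05 equiv), imidazole, DMF, 0 °C
Reagents that add atoms: TBSCl, CC(C)(C)[Si](C)(C)Cl
Why: The OH para to the prenyl is the only unhindered phenol, so it is silylated selectively.

**Step 9**
Reactants: 11
Product: 12, 1,3-bis(MOM) ether of 11
Conditions: MOMCl, NaH, THF/DMF, 0 °C
Reagents that add atoms: chloromethyl methyl ether, COCCl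
Why: Williamson-type protection of the two hindered phenols next to the prenyl.

**Step 10**
Reactants: 12
Product: 13, 4-prenyl-3,5-bis(MOM-oxy)phenol
Conditions: TBAF, THF, 0 °C
Reagents that add atoms: none
Why: Fluoride removes the silyl group and leaves the MOM groups and prenyl intact.

**Step 11**
Reactants: 13
Product: 14, 2-iodo-4-prenyl-3,5-bis(MOM-oxy)phenol
Conditions: NIS, MeCN, –20 °C
Reagents that add atoms: N-iodosuccinimide, O=C1CCC(=O)N1I
Why: Iodination ortho to the OH gives a single regioisomer because the two ortho positions are equivalent by symmetry.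

**Step 12**
Reactants: 8 and 14
Product: 15, (R)-3-hydroxy-3-(7-hydroxy-2,2-dimethyl-2H-chromen-6-yl)-1-[2-hydroxy-4,6-bis(MOM-oxy)-3-prenylphenyl]propan-1-one
Conditions: NiBr2·glyme (10 mol%), dtbbpy (12 mol%), 4CzIPN (2 mol%), i-Pr2NEt (3 equiv), DMA, blue LEDs (455 nm), 25 °C, 24 h
Reagents that add atoms: none
Why: Proposed new method: photoredox/Ni cross-electrophile coupling in which the aryl iodide 14 and the acyl C–O bond of the aryl lactone 8 form the aryl ketone, creating the key C4–C4a bond. The stereocenter is not touched. Mechanism: Ni(0) adds oxidatively to Ar–I, photoredox reduction gives Ar–Ni(I), which inserts into the lactone C(acyl)–OAr bond (the leaving group is the B-ring phenoxide), and reductive elimination gives the ketone. The closest known reactions are photoredox/Ni reductive couplings of aryl halides with anhydrides or active esters and Ni-catalysed C(acyl)–O activation of aryl esters.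

**Step 13**
Reactants: 15
Product: 16, 2'-O-MOM ether of 15
Conditions: MOMCl (1.1 equiv), K2CO3, acetone, 0 °C
Reagents that add atoms: chloromethyl methyl ether, COCCl
Why: Carbonate deprotonates only the acidic, non-chelated B-ring phenol, not the benzylic alcohol or the carbonyl-chelated A-ring OH. The free 2'-OH would otherwise form an o-quinone methide and racemise the carbinol in the next step.

**Step 14**
Reactants: 16
Product: 17, tri-MOM-protected (2S)-flavanone (compound 1 with all three phenols as MOM ethers)
Conditions: PPh3, DIAD, THF, 0.02 M, 0 °C → rt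
Reagents that add atoms: none
Why: Intramolecular Mitsunobu (6-exo SN2) by the only free A-ring phenol, the one away from the prenyl, so the prenyl ends up at C6. It inverts the (R)-carbinol to (S) at C2, and no chiral reagent is involved.

**Step 15**
Reactants: 17
Product: 1, target
Conditions: p-TsOH·H2O, MeOH, 40 °C
Reagents that add atoms: none
Why: Acid methanolysis removes the three aryl MOM ethers, and the flavanone, chromene and prenyl survive mild acid. C2 is not touched.

## Compound list
1 | target | CC(C)=CCc1c(O)cc2c(c1O)C(=O)C[C@@H](c1cc3c(cc1O)OC(C)(C)C=C3)O2 | target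
2 | methyl (2R,3S)-3-(4-methoxyphenyl)glycidate | COC(=O)[C@H]1[C@H](c2ccc(OC)cc2)O1 | starting material
3 | methyl (R)-3-hydroxy-3-(4-methoxyphenyl)propanoate | COC(=O)C[C@@H](O)c1ccc(OC)cc1 | intermediate
4 | benzoxasilole from 3 | COC(=O)C[C@H]1O[Si](CC)(CC)c2cc(OC)ccc21 | intermediate
5 | (4R)-4-hydroxy-7-methoxychroman-2-one | COc1ccc2c(c1)OC(=O)C[C@H]2O | intermediate
6 | 6-iodo derivative of 5 | COc1c(I)cc2c(c1)OC(=O)C[C@H]2O | intermediate
7 | 6-prenyl derivative of 5 | COc1c(CC=C(C)C)cc2c(c1)OC(=O)C[C@H]2O | intermediate
8 | chromene-fused lactone | CC1(C)C=Cc2cc3c(cc2O1)OC(=O)C[C@H]3O | intermediate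
9 | phloroglucinol | Oc1cc(O)cc(O)c1 | starting material
10 | 2-prenylphloroglucinol | CC(C)=CCc1c(O)cc(O)cc1O | intermediate
11 | 5-OTBS ether of 10 | CC(C)=CCc1c(O)cc(O[Si](C)(C)C(C)(C)C)cc1O | intermediate
12 | bis-MOM, TBS ether | CC(C)=CCc1c(OCOC)cc(O[Si](C)(C)C(C)(C)C)cc1OCOC | intermediate
13 | 4-prenyl-3,5-bis(MOM-oxy)phenol | CC(C)=CCc1c(OCOC)cc(O)cc1OCOC | intermediate
14 | 2-iodo-4-prenyl-3,5-bis(MOM-oxy)phenol | CC(C)=CCc1c(OCOC)cc(O)c(I)c1OCOC | intermediate
15 | β-hydroxy ketone | O=C(C[C@@H](O)c1cc2C=CC(C)(C)Oc2cc1O)c1c(O)cc(OCOC)c(CC=C(C)C)c1OCOC | intermediate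
16 | 2'-O-MOM β-hydroxy ketone | O=C(C[C@@H](O)c1cc2C=CC(C)(C)Oc2cc1OCOC)c1c(O)cc(OCOC)c(CC=C(C)C)c1OCOC | intermediate
17 | tri-MOM (2S)-flavanone | CC(C)=CCc1c(OCOC)cc2c(c1OCOC)C(=O)C[C@@H](c1cc3C=CC(C)(C)Oc3cc1OCOC)O2 | intermediate

**Totals:** 15 steps in total; the longest linear sequence is 10 steps (steps 1–6, then 12–15).

## Three steps most likely to fail
1. **Step 12 (proposed new method).** It may suffer protodeiodination of 14 or poor oxidative addition into the aryl lactone. Fallback (known chemistry): treat 14 with t-BuLi (2.2 equiv, THF, –78 °C) to make the aryllithium/phenoxide dianion, which acylates lactone 8 to give 15.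
2. **Step 14.** The 2,4-dioxygenated benzylic carbon can ionise and erode ee, and dehydration to the chalcone is possible. Fallback (changes approach): use the (2S,3R)-enantiomer of 2 with an A-ring iodide carrying F in place of the free OH. After coupling, close the ring by Cs2CO3/DMSO intramolecular SNAr, which retains the configuration at C2 because no bond to the stereocenter is broken.
3. **Step 2.** Selectivity and yield of the ortho C–H silylation on this ester are uncertain. Fallback: saponify 3, then carry out Pd(II)/oxidant carboxylate-directed ortho C–H lactonisation of the 3-arylpropanoic acid to give lactone 5 directly.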